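4 questions stood on 6 flasks, and 2 earlier runs were there to answer them.

| setting | Monday's | Thursday's | green | ochre | red | amber | blue | violet |
|---|---|---|---|---|---|---|---|---|
| substrate | 20 mM | 20 mM | 20 mM | 20 mM | 20 mM | 20 mM | 20 mM | 20 mM |
| catalyst | 37 µM | 170 µM | 40 µM | 25 µM | 10 µM | 60 µM | 150 µM | 12 µM |
| remark | run made earlier | run made earlier |  |  |  |  |  |  |
| time |  |  | 4.0 min | 4.0 min | 4.0 min | 4.0 min | 4.0 min | 4.0 min |

- all flasks from highest to lowest amount of target, in percent of the substrate charged, at 4.0 min (green / ochre / red / amber / blue / violet)
- the same order at 50 s (green / ochre / red / amber / blue / violet)
- the amount of target, in percent of the substrate charged of the flask you put first, at 4.0 min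
- the amount of target, in percent of the substrate charged of the flask you put last, at 4.0 min

- in a conversion other conformer counts as not yet reacted

| run | time / s | target / % |
|---|---|---|
| Monday's | 10.0 | 5.6 |
| Monday's | 20.0 | 11.0 |
| Monday's | 50.0 | 21.4 |
| Monday's | 120 | 38.7 |
| Thursday's | 15.0 | 30.8 |
| Thursday's | 40.0 | 58.8 |
| Thursday's | 80.0 | 76.4 |
| Thursday's | 120 | 82.9 |

(readings scatter by 0.5 percentage points)

I read these tables row against row, in shares of the charge. Monday's first row gave the catalyst's pace: 0.00560 s⁻¹, pseudo-first-order in substrate, which I took as proportional to the catalyst charge. Monday's last 2 rows gained target at a slope which, divided by that pace, put my estimate of free substrate between those rows at 44.1 % of the charge. Target averaged 30.0 % over those rows, so I estimated that 25.8 % was neither.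

I assumed that target and the missing part both grow from the same free substrate. Their ratio then compares the catalyst's rate with a leak that ignores the catalyst. Multiplying Monday's charge by missing over target gave 31.8 µM. Thursday's last rows, reckoned the same way, gave 30.0 µM from a very different charge.

I carried their mean, 30.9 µM, as the crossing charge, the catalyst charge at which catalyst and leak take substrate equally fast. On my assumption, a flask's charge over this crossing is its selectivity factor, and its target share of what leaves substrate is charge over charge plus crossing. Ochre lay below the crossing and green above it.

In this reckoning, share and total rate both rise with catalyst, so I ordered the flasks by catalyst at both times. With the exponential approach, I reckoned 82.8 % for blue and 18.9 % for red.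

The forecast gave the same orders, blue > amber > green > ochre > violet > red and blue > amber > green > ochre > violet > red, on the ground that “More catalyst always gives more target”. Its amounts differed from mine: 90 % for blue, higher than mine, and 20.5 % for red.

The flasks gave blue > amber > green > ochre > violet > red at 4.0 min and blue > amber > green > ochre > violet > red at 50 s, with 84.6 % in blue and 21.1 % in red.

    substrate ⇌ other conformer (K = 0.370, k = 0.240 min⁻¹)
    substrate → uncatalysed product (k = 0.0910 min⁻¹)
    catalyst + other conformer → catalyst + isomer of the product (k = 6600 M⁻¹ min⁻¹)
    substrate + catalyst → catalyst + target (k = 8900 M⁻¹ min⁻¹)

At 4.00 min in blue, the step to target used substrate 5.6 times as fast as the forward step to other conformer, and 0.330 % of the substrate charged was left. That blue amount of 84.6 % lay 5.4 percentage points under the forecast and 1.8 points over my reckoning from the crossing charge of 30.9 µM.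

For a flask like blue with 250 µM of catalyst, the crossing gives a share of 89.0 %. After 4.00 min that flask held 89.4 % of target, with 0.012 % of the substrate charged left.

Readings and results come from a simulation with made-up constants, and the scatter is random.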